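**Retrosynthetic overview**
1. Target ⇒ phenol deacetylation, hydroxyl-directed reduction of the C2 ketone and acylation of the C6 hydroxyl ⇒ diol ketone 13.
2. Key disconnection, C4–O: 13 ⇒ δ-hydroxy enone 11 by a boronic-acid-tethered oxa-Michael addition, with the oxygen delivered from O6 to C4.
3. 11 ⇒ ring-closing metathesis of diene 10; the seven-membered ring is formed second, onto the five-membered ring.
4. 10 ⇒ α′-methylation/allylation of enone 8 ⇒ Stork–Danheiser isopropyl transposition of aldol 6.
5. 6 ⇒ anti boron aldol of 3-ethoxycyclopent-2-en-1-one (five-membered ring bought) with 3-methylbut-3-enal, then lipase resolution.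

Assumption: carbon labels C1–C15 in the explanations follow daucane numbering (C1 = methyl-bearing ring-fusion carbon, C2 and C4 = carbinol carbons of the five-membered ring, C5 = ring-fusion CH, C6 = ester carbinol, C8=C9 = ring alkene); 1, 3 and 14 are bought.

**Route**

Step 1
Reactants: 1 3-methylbut-3-en-1-ol
Product: 2 3-methylbut-3-enal
Conditions: Dess–Martin periodinane, NaHCO3, CH2Cl2, 0 °C → rt; filtered solution used at once
Reagents that add atoms: none
Why: Dess–Martin oxidation under buffered, non-enolising conditions stops at the β,γ-unsaturated aldehyde without moving the alkene into conjugation, and no stereocentre is involved.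

Step 2
Reactants: 3 3-ethoxycyclopent-2-en-1-one; 2 3-methylbut-3-enal
Product: 5 rac-(5S,1′S)-3-ethoxy-5-(1-hydroxy-3-methylbut-3-en-1-yl)cyclopent-2-en-1-one, via boron enolate 4 (not isolated)
Conditions: (c-C6H11)2BCl, Et3N, Et2O, 0 °C; 2, −78 → −20 °C; then MeOH, pH 7 buffer, 30% H2O2, 0 °C
Reagents that add atoms: none
Why: boron-mediated aldol addition in which the ring forces the E(O)-enol borinate at the α′ carbon and its closed chair (Zimmerman–Traxler) transition state gives the anti aldol, the relative configuration of C5 and C6 of the target, as a racemate.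

Step 3
Reactants: 5 rac-(5S,1′S)-3-ethoxy-5-(1-hydroxy-3-methylbut-3-en-1-yl)cyclopent-2-en-1-one
Product: 6 (5S)-3-ethoxy-5-[(1S)-1-hydroxy-3-methylbut-3-en-1-yl]cyclopent-2-en-1-one
Conditions: Amano lipase PS (Burkholderia cepacia, immobilised), vinyl acetate, tert-butyl methyl ether, 30 °C, stopped near 55% conversion
Reagents that add atoms: none
Why: enzymatic kinetic resolution by transesterification in which, following the Kazlauskas rule, the lipase acetylates the (1′R) carbinol (large ring substituent, medium methallyl group) and leaves the (5S,1′S) alcohol, which fixes the absolute configuration of C5 and C6 (at most half of the material is kept).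

Step 4
Reactants: 6 (5S)-3-ethoxy-5-[(1S)-1-hydroxy-3-methylbut-3-en-1-yl]cyclopent-2-en-1-one
Product: 8 (4R)-4-[(1S)-1-hydroxy-3-methylbut-3-en-1-yl]-3-(propan-2-yl)cyclopent-2-en-1-one, via tertiary allylic carbinol 7 (not isolated)
Conditions: iPrMgCl, CeCl3 (3 equiv each), THF, −78 → 0 °C; then 1 M HCl, THF, 0 °C
Reagents that add atoms: isopropylmagnesium chloride CC(C)[Mg]Cl; water O
Why: Stork–Danheiser alkylative carbonyl transposition in which the weakly basic organocerium reagent adds 1,2 to the vinylogous ester carbonyl and acid hydrolysis of the enol ether with loss of water gives the β-isopropyl enone, leaving both stereocentres untouched.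

Step 5
Reactants: 8 (4R)-4-[(1S)-1-hydroxy-3-methylbut-3-en-1-yl]-3-(propan-2-yl)cyclopent-2-en-1-one
Product: 10 (4S,5R)-4-[(1S)-1-hydroxy-3-methylbut-3-en-1-yl]-5-methyl-3-(propan-2-yl)-5-(prop-2-en-1-yl)cyclopent-2-en-1-one, via 5-methyl enone 9 (not isolated)
Conditions: LiN(iPr)2 (2.2 equiv), THF, −78 °C; MeI (1.05 equiv), −78 → −40 °C; then LiN(iPr)2 (1.2 equiv), −78 °C; allyl bromide, −78 → −20 °C; H2O
Reagents that add atoms: iodomethane CI; allyl bromide C=CCBr
Why: sequential kinetic α′-alkylation of the cross-conjugated lithium dienolate (the lithium alkoxide stays inert, as in Fráter–Seebach dianion alkylations), in which the second electrophile, allyl bromide, enters the planar enolate anti to the bulky C5 side chain and so sets the quaternary C1 with allyl trans and methyl cis to that chain.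

Step 6
Reactants: 10 (4S,5R)-4-[(1S)-1-hydroxy-3-methylbut-3-en-1-yl]-5-methyl-3-(propan-2-yl)-5-(prop-2-en-1-yl)cyclopent-2-en-1-one
Product: 11 (3aS,4S,8aR)-4-hydroxy-6,8a-dimethyl-3-(propan-2-yl)-4,5,8,8a-tetrahydroazulen-1(3aH)-one
Conditions: second-generation Hoveyda–Grubbs catalyst [RuCl2(H2IMes)(=CH–C6H4-2-OiPr)] (5 mol %), toluene (5 mM), 80 °C
Reagents that add atoms: none
Why: ring-closing metathesis of the allyl and methallyl groups closes the seven-membered ring with the trisubstituted C8=C9 alkene, the trans arrangement of the two chains gives the trans-fused hydroazulene, and the hindered, electron-poor enone alkene does not take part.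

Step 7
Reactants: 11 (3aS,4S,8aR)-4-hydroxy-6,8a-dimethyl-3-(propan-2-yl)-4,5,8,8a-tetrahydroazulen-1(3aH)-one
Product: 13 (3R,3aS,4S,8aR)-3,4-dihydroxy-6,8a-dimethyl-3-(propan-2-yl)-3,3a,4,5,8,8a-hexahydroazulen-1(2H)-one, via cyclic phenylboronate 12 (not isolated)
Conditions: PhB(OH)2 (1.3 equiv), quinuclidine (20 mol %), N,N′-bis[3,5-bis(trifluoromethyl)phenyl]thiourea (20 mol %), 4 Å molecular sieves, toluene, 50 °C; then 30% H2O2, pH 7 phosphate buffer, THF, rt
Reagents that add atoms: phenylboronic acid OB(O)c1ccccc1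
Why: Proposed new method: the C6 hydroxyl condenses with PhB(OH)2 to a hemiboronate whose remaining B–OH, made nucleophilic by quinuclidine coordination at boron while the thiourea hydrogen-bonds the enone carbonyl, adds through a six-membered chair transition state to the β-carbon C4 of the β,β-disubstituted cyclopentenone, and because the O6–B tether hangs from C6 on the β-face of the five-membered ring it can reach C4 only from that face, so the tertiary C4–O bond forms cis to C6 (4β-O, isopropyl α) and is held as a neutral dioxaborinane that cannot revert by alkoxide expulsion before buffered H2O2 cleaves the B–C bond and frees the diol; the closest known reaction types are the boronic acid hemiester (tethered hydroxide) oxa-Michael addition to γ- and δ-hydroxy enones with a β-CH acceptor carbon and the hemiacetal-alkoxide tethered oxa-Michael addition, which to my knowledge have not been used to build a tertiary carbinol on a β,β-disubstituted cyclic enone.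

Step 8
Reactants: 13 (3R,3aS,4S,8aR)-3,4-dihydroxy-6,8a-dimethyl-3-(propan-2-yl)-3,3a,4,5,8,8a-hexahydroazulen-1(2H)-one; 14 4-acetoxybenzoyl chloride
Product: 15 (3R,3aS,4S,8aR)-3-hydroxy-6,8a-dimethyl-1-oxo-3-(propan-2-yl)-1,2,3,3a,4,5,8,8a-octahydroazulen-4-yl 4-(acetyloxy)benzoate
Conditions: pyridine, DMAP (10 mol %), CH2Cl2, 0 °C
Reagents that add atoms: none
Why: DMAP-catalysed acylation (nucleophilic acyl substitution) is chemoselective for the secondary C6 hydroxyl because the tertiary C4 hydroxyl does not react, and no stereocentre changes.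

Step 9
Reactants: 15 (3R,3aS,4S,8aR)-3-hydroxy-6,8a-dimethyl-1-oxo-3-(propan-2-yl)-1,2,3,3a,4,5,8,8a-octahydroazulen-4-yl 4-(acetyloxy)benzoate
Product: 16 (1S,3R,3aS,4S,8aR)-1,3-dihydroxy-6,8a-dimethyl-3-(propan-2-yl)-1,2,3,3a,4,5,8,8a-octahydroazulen-4-yl 4-(acetyloxy)benzoate
Conditions: Me4NBH(OAc)3 (5 equiv), MeCN/AcOH 1:1, −30 → −10 °C
Reagents that add atoms: none
Why: Evans–Saksena hydroxyl-directed reduction in which the 4β-hydroxyl exchanges an acetate on boron and delivers hydride intramolecularly to the β-face of the C2 ketone, giving the 2α-alcohol (trans-1,3-diol) while both esters survive.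

Step 10
Reactants: 16 (1S,3R,3aS,4S,8aR)-1,3-dihydroxy-6,8a-dimethyl-3-(propan-2-yl)-1,2,3,3a,4,5,8,8a-octahydroazulen-4-yl 4-(acetyloxy)benzoate
Product: 17 (1S,3R,3aS,4S,8aR)-1,3-dihydroxy-6,8a-dimethyl-3-(propan-2-yl)-1,2,3,3a,4,5,8,8a-octahydroazulen-4-yl 4-hydroxybenzoate
Conditions: pyrrolidine (3 equiv), CH2Cl2, 0 °C
Reagents that add atoms: none
Why: aminolysis (acyl transfer) cleaves the activated aryl acetate far faster than the hindered secondary benzoate, which is further deactivated once the phenol is free, and no stereocentre is touched.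

**Compound list**
1 | 3-methylbut-3-en-1-ol | CC(=C)CCO | starting material
2 | 3-methylbut-3-enal | CC(=C)CC=O | intermediate
3 | 3-ethoxycyclopent-2-en-1-one | CCOC1=CC(=O)CC1 | starting material
4 | dicyclohexyl[(4-ethoxycyclopenta-1,3-dien-2-yl)oxy]borane (boron enolate of 3) | CCOC1=CC(OB(C2CCCCC2)C2CCCCC2)=CC1 | intermediate
5 | rac-(5S,1′S)-3-ethoxy-5-(1-hydroxy-3-methylbut-3-en-1-yl)cyclopent-2-en-1-one (anti aldol, 1:1 mixture of 6 and its mirror image) | CCOC1=CC(=O)[C@@H](C1)[C@@H](O)CC(C)=C.CCOC1=CC(=O)[C@H](C1)[C@H](O)CC(C)=C | intermediate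
6 | (5S)-3-ethoxy-5-[(1S)-1-hydroxy-3-methylbut-3-en-1-yl]cyclopent-2-en-1-one | CCOC1=CC(=O)[C@@H](C1)[C@@H](O)CC(C)=C | intermediate
7 | (5S)-3-ethoxy-5-[(1S)-1-hydroxy-3-methylbut-3-en-1-yl]-1-(propan-2-yl)cyclopent-2-en-1-ol (new carbinol centre not controlled) | CCOC1=CC(O)(C(C)C)[C@@H](C1)[C@@H](O)CC(C)=C | intermediate
8 | (4R)-4-[(1S)-1-hydroxy-3-methylbut-3-en-1-yl]-3-(propan-2-yl)cyclopent-2-en-1-one | O=C1C=C(C(C)C)[C@@H](C1)[C@@H](O)CC(C)=C | intermediate
9 | (4R)-4-[(1S)-1-hydroxy-3-methylbut-3-en-1-yl]-5-methyl-3-(propan-2-yl)cyclopent-2-en-1-one (both C5 epimers) | CC1C(=O)C=C(C(C)C)[C@@H]1[C@@H](O)CC(C)=C | intermediate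
10 | (4S,5R)-4-[(1S)-1-hydroxy-3-methylbut-3-en-1-yl]-5-methyl-3-(propan-2-yl)-5-(prop-2-en-1-yl)cyclopent-2-en-1-one | C=CC[C@]1(C)[C@@H]([C@@H](O)CC(C)=C)C(C(C)C)=CC1=O | intermediate
11 | (3aS,4S,8aR)-4-hydroxy-6,8a-dimethyl-3-(propan-2-yl)-4,5,8,8a-tetrahydroazulen-1(3aH)-one | CC1=CC[C@]2(C)[C@@H]([C@@H](O)C1)C(C(C)C)=CC2=O | intermediate
12 | cyclic phenylboronate of 13 (O4–B(Ph)–O6 dioxaborinane, cis-fused to the five-membered ring) | CC1=CC[C@]2(C)[C@@H]([C@@H](OB(c3ccccc3)O4)C1)[C@]4(C(C)C)CC2=O | intermediate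
13 | (3R,3aS,4S,8aR)-3,4-dihydroxy-6,8a-dimethyl-3-(propan-2-yl)-3,3a,4,5,8,8a-hexahydroazulen-1(2H)-one | CC1=CC[C@]2(C)[C@@H]([C@@H](O)C1)[C@](O)(C(C)C)CC2=O | intermediate
14 | 4-acetoxybenzoyl chloride | CC(=O)Oc1ccc(cc1)C(Cl)=O | starting material
15 | (3R,3aS,4S,8aR)-3-hydroxy-6,8a-dimethyl-1-oxo-3-(propan-2-yl)-1,2,3,3a,4,5,8,8a-octahydroazulen-4-yl 4-(acetyloxy)benzoate | CC1=CC[C@]2(C)[C@@H]([C@@H](OC(=O)c3ccc(OC(C)=O)cc3)C1)[C@](O)(C(C)C)CC2=O | intermediate
16 | (1S,3R,3aS,4S,8aR)-1,3-dihydroxy-6,8a-dimethyl-3-(propan-2-yl)-1,2,3,3a,4,5,8,8a-octahydroazulen-4-yl 4-(acetyloxy)benzoate | CC1=CC[C@]2(C)[C@@H]([C@@H](OC(=O)c3ccc(OC(C)=O)cc3)C1)[C@](O)(C(C)C)C[C@@H]2O | intermediate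
17 | (1S,3R,3aS,4S,8aR)-1,3-dihydroxy-6,8a-dimethyl-3-(propan-2-yl)-1,2,3,3a,4,5,8,8a-octahydroazulen-4-yl 4-hydroxybenzoate | CC1=CC[C@]2(C)[C@@H]([C@@H](OC(=O)c3ccc(O)cc3)C1)[C@](O)(C(C)C)C[C@@H]2O | target

**Step count and risks**

Total step count: 10. Longest linear sequence: 10 steps (1 → 17); 3 and 14 enter at steps 2 and 8.

The three steps most likely to fail are the tethered oxa-Michael addition (step 7), the one-pot double alkylation (step 5) and the directed reduction (step 9).

The oxa-Michael addition of step 7 is new. The acceptor carbon is fully substituted, the equilibrium may lie on the enone side, and the amine could epimerise C5 through the dienolate. A simple intermolecular epoxidation or conjugate borylation would be expected to attack C4 anti to C6, on the wrong face, so the fallback keeps the hydroxyl-directed logic but uses known reactions. It sets out from 11 and comes back to the route at 13.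
- Silylation of 11 (TBSOTf, 2,6-lutidine) gives the silyl ether F5.
- Luche reduction (NaBH4, CeCl3·7H2O, MeOH, −40 °C) puts hydride on the α-face, anti to the angular methyl, and gives the 2β-allylic alcohol F6.
- VO(acac)2 with tBuOOH epoxidises the C3=C4 alkene syn to that hydroxyl and gives the 3β,4β-epoxy alcohol F7.
- LiAlH4 opens the epoxide at the secondary carbon C3 and gives the 2β,4β-diol F8.
- Dess–Martin oxidation of the secondary alcohol gives the β-hydroxy ketone F9, and Bu4NF then frees 13.

The double alkylation of step 5 can suffer from over-methylation, γ-deprotonation next to the alkoxide, or a modest diastereomer ratio at the quaternary carbon. The fallback sets out from 8 and comes back at 10, replacing the second enolate alkylation by a palladium π-allyl process.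
- TBSOTf with 2,6-lutidine gives the silyl ether F1.
- LiN(iPr)2 and MeI give the 5-methyl enone F2.
- LiN(SiMe3)2, TMEDA and allyl chloroformate trap the α′-enolate on oxygen as the allyl enol carbonate F3.
- Pd(PPh3)4 in THF brings about the Tsuji decarboxylative allylation, again anti to the C5 side chain, and gives the quaternary silyl ether F4; Bu4NF then gives 10.

The directed reduction of step 9 may be slow or unselective, because the ketone is neopentyl and the directing hydroxyl is tertiary. Undirected hydride would attack from the α-face and give the wrong 2β-alcohol. The fallback sets out from 15 and comes back at 16, replacing substrate direction by reagent control: (R)-2-methyl-CBS-oxazaborolidine with catecholborane in toluene at −78 °C, which spares the ring alkene and both esters and, by the usual large/small model (quaternary C1 against CH2), places hydride on the β-face. It makes no new compound (F0).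

Further compounds
F1 | step 5 | (4R)-4-[(1S)-1-(tert-butyldimethylsilyloxy)-3-methylbut-3-en-1-yl]-3-(propan-2-yl)cyclopent-2-en-1-one (TBS ether of 8) | O=C1C=C(C(C)C)[C@@H](C1)[C@@H](O[Si](C)(C)C(C)(C)C)CC(C)=C
F2 | step 5 | 5-methyl derivative of F1 (both C5 epimers) | CC1C(=O)C=C(C(C)C)[C@@H]1[C@@H](O[Si](C)(C)C(C)(C)C)CC(C)=C
F3 | step 5 | allyl enol carbonate of F2 (allyl cyclopenta-1,4-dien-1-yl carbonate, enol double bond C1=C2) | CC1=C(OC(=O)OCC=C)C=C(C(C)C)[C@@H]1[C@@H](O[Si](C)(C)C(C)(C)C)CC(C)=C
F4 | step 5 | TBS ether of 10 | C=CC[C@]1(C)[C@@H]([C@@H](O[Si](C)(C)C(C)(C)C)CC(C)=C)C(C(C)C)=CC1=O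
F5 | step 7 | TBS ether of 11 | CC1=CC[C@]2(C)[C@@H]([C@@H](O[Si](C)(C)C(C)(C)C)C1)C(C(C)C)=CC2=O
F6 | step 7 | 2β-allylic alcohol from 1,2-reduction of F5 (hydroxyl cis to the C1 methyl) | CC1=CC[C@]2(C)[C@@H]([C@@H](O[Si](C)(C)C(C)(C)C)C1)C(C(C)C)=C[C@H]2O
F7 | step 7 | 3β,4β-epoxy-2β-alcohol from F6 | CC1=CC[C@]2(C)[C@@H]([C@@H](O[Si](C)(C)C(C)(C)C)C1)[C@@]3(C(C)C)O[C@H]3[C@H]2O
F8 | step 7 | 2β,4β-diol, 6-O-TBS ether | CC1=CC[C@]2(C)[C@@H]([C@@H](O[Si](C)(C)C(C)(C)C)C1)[C@](O)(C(C)C)C[C@H]2O
F9 | step 7 | 6-O-TBS ether of 13 | CC1=CC[C@]2(C)[C@@H]([C@@H](O[Si](C)(C)C(C)(C)C)C1)[C@](O)(C(C)C)CC2=O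
F0 | step 9 | none | none
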